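## The problem

The target, [(3R,4S,5R,6S)-5-(benzoyloxy)-3,4,6-trihydroxycyclohex-1-en-1-yl]methyl benzoate 18, is a single cyclohexene ring with one exocyclic carbon. With C1 the alkene carbon that bears C7, C2 the alkene CH and C3 to C6 the four contiguous carbinol carbons, there is no ring fusion to solve, only oxygenation, configuration and acylation pattern. O3 and O6 stand on one face and O4 and O5 on the other, a near-meso array whose symmetry is broken only by C7 on C1. The absolute configuration therefore has to come from a reagent that tells apart the two faces of a flat, achiral precursor. Once one centre exists the others can follow from it: an oxygen at C3 can send a cis-dihydroxylation of C4=C5 to the opposite face, and the C4/C5 hydroxyls can then deliver hydride to a C6 carbonyl from their own face, giving the trans C5/C6 relationship. Only O5 and O7 of the five oxygens are benzoylated, so one secondary hydroxyl flanked by two others must be acylated selectively; the benzoates migrate under base, which restricts the late steps to neutral or mildly acidic conditions. The allylic carbinols and every cyclohexadiene intermediate are one dehydration or one loss of methanol away from a benzene ring, so strong acid is excluded as well. The opening is that O3 and O6 are para across the six-membered ring, C7 is ortho to O6, and C2, C4 and C5 carry hydrogen: this is the substitution pattern of 2,5-dimethoxybenzyl alcohol 1, whose ring can be dearomatised at exactly these two oxygen-bearing carbons.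

## Retrosynthesis

**O5 benzoate (18 to 15 and 16).** The last bond cut is the ester C–O bond at O5. Direct benzoylation of tetrol 15 would favour the less hindered hydroxyls at C3 and C4. Delivering the benzoyl carbon as trimethyl orthobenzoate 16 through the cyclic orthoester 17 confines it to the only cis-diol, O4/O5, and the opening of such orthoesters favours the axial oxygen, here O5. The precursor 15 carries a single ester and no protecting group. The forward step has to stay acidic, so that no acyl group migrates, and has to open 17 toward O5.

**C6 carbinol (15 to 14).** The C6–H bond is cut next, tracing the carbinol to the enone 14. C6 is chosen over C3 for the late reduction because the hydroxyls at C4 and C5, already in place, can direct hydride to it from their own face; an undirected reagent would be expected to approach from the opposite face and give the cis C5/C6 isomer. The precursor has three stereocentres instead of four. The forward reaction must be an internal hydride delivery.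

**C6 ketone and O3 silyl ether (14 to 13).** The C6 carbonyl is traced to a dimethyl ketal and the free O3 to a triethylsilyl ether, both of which one mild aqueous acid treatment should remove. The ketone has to stay masked until C4 and C5 are sp3: a C6 ketone beside a C3 carbinol in a cyclohexadiene is the tautomer of a hydroquinone ether and would aromatise. Precursor 13 is the fully protected form of the same three stereocentres.

**C4–O and C5–O (13 to 12).** Both bonds are cut together as a cis-dihydroxylation of diene 12. The alternative of building the diol before C3 is set would leave no element to control the face. Precursor 12 has a single stereocentre. The forward reaction must add anti to the C3 silyloxy group and must choose C4=C5 over C1=C2; the fully substituted C1 and the allylic benzoate on C7 are relied on for the second point.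

**C3–H, with a temporary C4–I (12 to 11, 10, 9 and 8).** The C3–H bond is cut as an oxazaborolidine-catalysed reduction of a C3 ketone. In dienone 8 the carbonyl is flanked by two CH= groups that differ only at the β-carbons, too far from the catalyst to be told apart. The design therefore places iodine on C4, giving 9, so that the reduction distinguishes an α-iodovinyl arm from a CH= arm, a well-established pairing. The iodine is removed again after silylation (10 to 11 to 12). This costs two steps and buys a defensible source of the absolute configuration. Precursor 8 is achiral and planar.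

**O7 benzoate and silyl ether (8 to 6 and 7, 6 to 5).** The O7 ester bond is cut to benzoyl chloride 7 and the hydroxymethyl dienone 6, and 6 is traced to its silyl ether 5. The exchange is placed here because O7 is the only hydroxyl in 6, so no selectivity is needed. The benzoate cannot be carried from the start, since methanolic hydroxide would cleave it in the electrolysis.

**C3 ketone from the bisketal (5 to 4).** The C3 carbonyl is traced to the second dimethyl ketal of 4. Of the two ketals, the one at C3 should ionise first, because the positive charge of its oxocarbenium ion reaches C1, which bears the C7 carbon. The precursor 4 is symmetrical apart from C7. The forward hydrolysis must stop at the monoketal and must not touch the silyl ether.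

**C3–O and C6–O (4 to 2 and 3).** This is the strategic cut. The two ketal C–OMe bonds at C3 and C6 are removed, which restores the arene 2; two equivalents of methanol 3 are the other component. No chemical oxidant is needed, and the whole carbon skeleton with C7, the C1=C2 alkene of the target and the C4=C5 alkene reserved for the diol all come from a flat commercial arene. The forward reaction must add methanol at the two methoxy-bearing carbons only.

**O7 silyl ether (2 to 1).** The Si–O bond is cut to give commercial 2,5-dimethoxybenzyl alcohol 1. The silyl ether is needed only to keep the benzylic hydroxyl out of the anodic chemistry.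

## Roads not taken

**Alternative 1:** The ring would be cut at C2–C3 and C1–C6 and closed by a [4+2] cycloaddition. The diene is (1E,3E)-buta-1,3-diene-1,4-diyl diacetate A2 and the dienophile is 3-propioloyl-1,3-oxazolidin-2-one A3, activated by Cu(OTf)2 (divalent copper) with a chiral tert-butyl bis(oxazoline). The product would be the cis-3,6-diacetoxy cyclohexa-1,4-diene imide A1.
- Merits: one step closes the ring, brings in C7 at the acid level and sets C3 and C6 cis under catalyst control. A later dihydroxylation of C4=C5 in A1 would be pushed to the correct face by two allylic acyloxy groups, a stronger bias than the single silyl ether of the chosen route.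
- Weak points: chelate control by copper bis(oxazoline) complexes is established for alkenoyl imides, whereas the alkynoyl group of A3 is linear and offers the ligand little to discriminate. A2 is a deactivated diene. A1 carries two doubly allylic acetates and can lose acetic acid to an aromatic ester under the Lewis acid. Afterwards the imide must be reduced to the C7 alcohol beside two acetates, and the acetates on O3 and O6 must be removed while benzoates go onto O5 and O7.
- Comparison: if the cycloaddition worked, this road would reach a core with two stereocentres faster than the chosen plan, whose key step creates none. Against that, the chosen plan rests on a known electrolysis of exactly this substitution pattern and on stereocentre-forming steps of established types.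

**Alternative 2:** The C4–O and C5–O bonds would be formed first. Toluene dioxygenase in whole cells adds dioxygen across the 2,3-bond of bromobenzene A5 to give (1S,2S)-3-bromocyclohexa-3,5-diene-1,2-diol A4. The two carbinols of A4 map onto C4 and C5 with the correct absolute configuration, and its CBr carbon becomes C6.
- Merits: the enzyme delivers enantiopurity from the cheap arene A5 without the iodination, reduction and deiodination detour. After acetonide protection of A4, a 1,4-dioxygenation of the diene anti to the protected diol would place O3 and O6 cis to each other and trans to O4/O5 in one operation. In stereocontrol this road is better than the chosen one.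
- Weak points: A5 has no seventh carbon, so the C1–C7 bond has to be made later on a densely oxygenated enone. The bromine of A4 sits on the carbon that must become a carbinol. A4 dimerises on storage and needs fermentation or costly purchase. The O4/O5 differentiation problem is unchanged.
- Comparison: against the better enantiocontrol the chosen plan sets the complete seven-carbon skeleton from a cheap arene in two steps, no biocatalyst, and the O7 benzoate installed while O7 is the only hydroxyl.

**Alternative 3:** The ring would be cut at C3–C4 and C5–C6. The pyrone component is the coumalic acid imide A7, 3-(2-oxo-2H-pyran-5-carbonyl)-1,3-oxazolidin-2-one. Bound to Cu(OTf)2 and a chiral bis(oxazoline), A7 would add 2,2-dimethyl-1,3-dioxole A8 across pyrone C3 and C6. Loss of CO2 from the bridged lactone would then give the acetonide-protected diene imide A6.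
- Merits: the cis-diol arrives already protected, C7 is present at the acid level, and the diene of A6 is set up for 1,4-dioxygenation anti to the acetonide.
- Weak points: the chiral Lewis acid sits on the exocyclic acyl group of A7, remote from the forming bonds, so enantiocontrol is thinly supported. CO2 loss needs heat, under which A6 can aromatise or add a second molecule of A8. A8 is volatile and has to be prepared, and A7 has to be made from coumalic acid. The imide must still be reduced and O3 and O6 introduced separately, and the acetonide does not distinguish O4 from O5.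
- Comparison: this road offers what Alternative 2 offers, but with a speculative key step. Its one advantage over the chosen plan is a diol that comes with the ring; the chosen plan obtains ring, C7 and both para oxygens from a single known reaction.

Key step: step 2

Remark on the chemistry: all intermediates are numbered as the target (C1 carries C7, C2 is the alkene CH, C3 to C6 carry oxygen). Descriptors that change in steps 9 to 12 without a bond to the stereocentre being made or broken reflect changed substituent priorities only.

## Route

Step 1
Reactants: 1 2,5-dimethoxybenzyl alcohol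
Product: 2 tert-butyl[(2,5-dimethoxyphenyl)methoxy]dimethylsilane
Conditions: t-BuMe2SiCl, imidazole, DMF, 0 °C to rt
Reagents that add atoms: tert-butyl(chloro)dimethylsilane, CC(C)(C)[Si](C)(C)Cl
Why: Silylation of a primary benzylic alcohol with a silyl chloride and imidazole is routine; the ether keeps the C7 oxygen from forming an alkoxide that the anode would oxidise, and it should survive cold methanolic KOH.

Step 2
Reactants: 2 tert-butyl[(2,5-dimethoxyphenyl)methoxy]dimethylsilane; 3 methanol
Product: 4 tert-butyl(dimethyl)[(3,3,6,6-tetramethoxycyclohexa-1,4-dien-1-yl)methoxy]silane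
Conditions: Pt anode, Pt cathode, undivided cell, constant current, KOH (1%) in MeOH, 0 °C
Reagents that add atoms: methanol, CO
Why: The anode removes one electron from the electron-rich 1,4-dimethoxyarene, and the radical cation, whose positive charge lies mainly on the two methoxy-bearing carbons, is captured there by methoxide or methanol. The resulting cyclohexadienyl radical is oxidised to a methoxy-stabilised cation, which takes up a second molecule of methanol at the para methoxy-bearing carbon; two equivalents of methanol are thus built in, one counted as reactant 3 and the other drawn from the same solvent, and the new C3–O and C6–O bonds turn the ring into a cyclohexa-1,4-diene with ketals at C3 and C6. The cathode reduces methanol to dihydrogen and methoxide, which keeps the medium basic and protects the acid-labile bisketal. The closest known reaction type is the anodic methoxylation of 1,4-dimethoxybenzenes to quinone bisketals in methanolic KOH, a two-electron oxidative dearomatisation. No ring closes and no stereocentre forms. The step needs ipso,ipso (para) addition in preference to substitution at the benzylic C7 position or at the ring CH carbons. The para-dimethoxy pattern secures this, because both the charge distribution of the radical cation and the stability of the intermediate oxocarbenium ion favour the oxygenated carbons, and the high methoxide concentration makes capture at the ring faster than loss of a benzylic proton. Over-oxidation should be limited because 4 has lost the aromatic π system and is oxidised at a much higher potential than 2.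

Step 3
Reactants: 4 tert-butyl(dimethyl)[(3,3,6,6-tetramethoxycyclohexa-1,4-dien-1-yl)methoxy]silane
Product: 5 tert-butyl[(6,6-dimethoxy-3-oxocyclohexa-1,4-dien-1-yl)methoxy]dimethylsilane
Conditions: AcOH (2% aq.), acetone, 0 °C
Reagents that add atoms: water, O
Why: Acid-catalysed monohydrolysis of a quinone bisketal; the C3 ketal ionises faster because its oxocarbenium ion places positive charge on C1, where the C7 carbon donates, whereas ionisation at C6 would put the inductively withdrawing CH2O group next to the cationic carbon. Hydrolysis should stop at the monoketal because the C3 carbonyl destabilises the second oxocarbenium ion, and the dilute acid leaves the silyl ether intact.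

Step 4
Reactants: 5 tert-butyl[(6,6-dimethoxy-3-oxocyclohexa-1,4-dien-1-yl)methoxy]dimethylsilane
Product: 6 3-(hydroxymethyl)-4,4-dimethoxycyclohexa-2,5-dien-1-one
Conditions: HF·pyridine, pyridine, THF, 0 °C
Reagents that add atoms: none
Why: Fluoride cleavage of a primary silyl ether; buffered, water-free HF·pyridine is chosen so that neither base (conjugate addition to the dienone) nor aqueous acid (loss of the remaining ketal) intervenes.

Step 5
Reactants: 6 3-(hydroxymethyl)-4,4-dimethoxycyclohexa-2,5-dien-1-one; 7 benzoyl chloride
Product: 8 (6,6-dimethoxy-3-oxocyclohexa-1,4-dien-1-yl)methyl benzoate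
Conditions: pyridine, 4-(dimethylamino)pyridine (cat.), CH2Cl2, 0 °C
Reagents that add atoms: none
Why: Acylation of a primary allylic alcohol with an acid chloride under nucleophilic catalysis; the O7 benzoate of the target is placed while O7 is the only hydroxyl, and its electron withdrawal should later deactivate C1=C2 toward osmylation.

Step 6
Reactants: 8 (6,6-dimethoxy-3-oxocyclohexa-1,4-dien-1-yl)methyl benzoate
Product: 9 (4-iodo-6,6-dimethoxy-3-oxocyclohexa-1,4-dien-1-yl)methyl benzoate
Conditions: I2, pyridine, CH2Cl2, 0 °C to rt
Reagents that add atoms: iodine, II
Why: α-Iodination of an enone with iodine and pyridine by addition–elimination (pyridine adds at the β-carbon, the enolate is iodinated, pyridine leaves); only the arm whose β-carbon C5 bears hydrogen should take up pyridine readily, C1 being fully substituted, so iodine should enter C4. The iodine is a temporary control element that makes the two arms flanking the C3 carbonyl different for step 7.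

Step 7
Reactants: 9 (4-iodo-6,6-dimethoxy-3-oxocyclohexa-1,4-dien-1-yl)methyl benzoate
Product: 10 [(3R)-3-hydroxy-4-iodo-6,6-dimethoxycyclohexa-1,4-dien-1-yl]methyl benzoate
Conditions: (S)-1-methyl-3,3-diphenyltetrahydro-1H,3H-pyrrolo[1,2-c][1,3,2]oxazaborole [(S)-Me-CBS] (20 mol%), catecholborane, toluene, −78 °C; pH 7 buffer
Reagents that add atoms: none
Why: Corey–Bakshi–Shibata reduction; the α-iodovinyl arm (C4) should act as the large group and the CH= arm (C2) as the small one, as with 2-halocycloalk-2-enones, so the (S)-oxazaborolidine should deliver hydride to the face that gives the (3R) carbinol. Catecholborane at low temperature reduces only the catalyst-bound ketone in the 1,2-sense and leaves the benzoate and alkenes alone, and the neutral work-up avoids aromatisation of the dienol ketal.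

Step 8
Reactants: 10 [(3R)-3-hydroxy-4-iodo-6,6-dimethoxycyclohexa-1,4-dien-1-yl]methyl benzoate
Product: 11 {(3R)-4-iodo-6,6-dimethoxy-3-[(triethylsilyl)oxy]cyclohexa-1,4-dien-1-yl}methyl benzoate
Conditions: Et3SiCl, imidazole, CH2Cl2, 0 °C
Reagents that add atoms: chlorotriethylsilane, CC[Si](Cl)(CC)CC
Why: Silylation with a silyl chloride and imidazole is non-acidic, as the aromatisation-prone dienol ketal requires; the triethylsilyl ether supplies the bulk for face selection in step 10 and is labile enough to leave together with the ketal in step 11.

Step 9
Reactants: 11 {(3R)-4-iodo-6,6-dimethoxy-3-[(triethylsilyl)oxy]cyclohexa-1,4-dien-1-yl}methyl benzoate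
Product: 12 {(3S)-6,6-dimethoxy-3-[(triethylsilyl)oxy]cyclohexa-1,4-dien-1-yl}methyl benzoate
Conditions: Bu3SnH, Et3B (cat.), air, toluene, 0 °C to rt
Reagents that add atoms: none
Why: Radical chain hydrodehalogenation of a vinyl iodide, initiated by Et3B and air at or below room temperature; the conditions are neutral, leave C3 untouched and avoid zerovalent palladium, which could ionise the allylic benzoate.

Step 10
Reactants: 12 {(3S)-6,6-dimethoxy-3-[(triethylsilyl)oxy]cyclohexa-1,4-dien-1-yl}methyl benzoate
Product: 13 {(3R,4R,5S)-4,5-dihydroxy-6,6-dimethoxy-3-[(triethylsilyl)oxy]cyclohex-1-en-1-yl}methyl benzoate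
Conditions: OsO4 (cat.), N-methylmorpholine N-oxide, acetone/H2O, 0 °C to rt
Reagents that add atoms: osmium tetroxide, O=[Os](=O)(=O)=O; N-methylmorpholine N-oxide, C[N+]1([O-])CCOCC1; water, O
Why: Upjohn dihydroxylation; OsO4 should add to C4=C5 on the face opposite the allylic silyloxy group at C3 (Kishi model), the C6 ketal presenting one methoxy group to each face and exerting no bias, which sets C4 and C5. C4=C5 should react before C1=C2 because C1 is fully substituted, flanked by the quaternary ketal carbon and deactivated by the allylic benzoate.

Step 11
Reactants: 13 {(3R,4R,5S)-4,5-dihydroxy-6,6-dimethoxy-3-[(triethylsilyl)oxy]cyclohex-1-en-1-yl}methyl benzoate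
Product: 14 [(3R,4S,5S)-3,4,5-trihydroxy-6-oxocyclohex-1-en-1-yl]methyl benzoate
Conditions: AcOH/THF/H2O (3:1:1), rt
Reagents that add atoms: water, O
Why: Aqueous acetic acid should hydrolyse the allylic dimethyl ketal to the conjugated C6 ketone and cleave the secondary triethylsilyl ether in the same operation; the primary benzoate is stable and the medium is too weakly acidic to dehydrate the β-hydroxy ketone.

Step 12
Reactants: 14 [(3R,4S,5S)-3,4,5-trihydroxy-6-oxocyclohex-1-en-1-yl]methyl benzoate
Product: 15 [(3R,4S,5R,6S)-3,4,5,6-tetrahydroxycyclohex-1-en-1-yl]methyl benzoate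
Conditions: Me4NBH(OAc)3, MeCN/AcOH (1:1), −30 to 0 °C
Reagents that add atoms: none
Why: Evans–Saksena hydroxyl-directed reduction; the borohydride exchanges an acetate for the C5 or C4 hydroxyl and delivers hydride to the face of the C6 carbonyl on which these hydroxyls stand, so O6 should end trans to O5 (6S). Triacetoxyborohydride reduces an enone carbonyl only slowly without such delivery, so undirected attack and 1,4-reduction should not compete, and the acidic medium disfavours benzoate migration.

Step 13
Reactants: 15 [(3R,4S,5R,6S)-3,4,5,6-tetrahydroxycyclohex-1-en-1-yl]methyl benzoate; 16 trimethyl orthobenzoate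
Product: 18 [(3R,4S,5R,6S)-5-(benzoyloxy)-3,4,6-trihydroxycyclohex-1-en-1-yl]methyl benzoate, via cyclic 4,5-orthobenzoate 17 (not isolated)
Conditions: camphorsulfonic acid (cat.), MeCN, rt; then AcOH/H2O (4:1), rt
Reagents that add atoms: water, O
Why: Acid-catalysed orthoester exchange should select the only cis-1,2-diol (O4/O5) to give the five-membered cyclic orthobenzoate 17; aqueous acid opens it through the dioxolanylium ion and hemiorthoester, which collapses to the axial ester and equatorial alcohol. With O6 pseudoaxial to avoid allylic 1,2-strain with C7, O5 is the axial oxygen, so the benzoate should end on O5; no base is used, so both benzoates should stay in place.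

## Compound list

1 | 2,5-dimethoxybenzyl alcohol | COc1ccc(OC)c(CO)c1 | starting material
2 | tert-butyl[(2,5-dimethoxyphenyl)methoxy]dimethylsilane | COc1ccc(OC)c(CO[Si](C)(C)C(C)(C)C)c1 | intermediate
3 | methanol | CO | starting material
4 | tert-butyl(dimethyl)[(3,3,6,6-tetramethoxycyclohexa-1,4-dien-1-yl)methoxy]silane | COC1(OC)C=CC(OC)(OC)C(CO[Si](C)(C)C(C)(C)C)=C1 | intermediate
5 | tert-butyl[(6,6-dimethoxy-3-oxocyclohexa-1,4-dien-1-yl)methoxy]dimethylsilane | O=C1C=CC(OC)(OC)C(CO[Si](C)(C)C(C)(C)C)=C1 | intermediate
6 | 3-(hydroxymethyl)-4,4-dimethoxycyclohexa-2,5-dien-1-one | O=C1C=CC(OC)(OC)C(CO)=C1 | intermediate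
7 | benzoyl chloride | O=C(Cl)c1ccccc1 | starting material
8 | (6,6-dimethoxy-3-oxocyclohexa-1,4-dien-1-yl)methyl benzoate | O=C1C=CC(OC)(OC)C(COC(=O)c2ccccc2)=C1 | intermediate
9 | (4-iodo-6,6-dimethoxy-3-oxocyclohexa-1,4-dien-1-yl)methyl benzoate | O=C1C(I)=CC(OC)(OC)C(COC(=O)c2ccccc2)=C1 | intermediate
10 | [(3R)-3-hydroxy-4-iodo-6,6-dimethoxycyclohexa-1,4-dien-1-yl]methyl benzoate | O=C(OCC1=C[C@@H](O)C(I)=CC1(OC)OC)c1ccccc1 | intermediate
11 | {(3R)-4-iodo-6,6-dimethoxy-3-[(triethylsilyl)oxy]cyclohexa-1,4-dien-1-yl}methyl benzoate | O=C(OCC1=C[C@@H](O[Si](CC)(CC)CC)C(I)=CC1(OC)OC)c1ccccc1 | intermediate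
12 | {(3S)-6,6-dimethoxy-3-[(triethylsilyl)oxy]cyclohexa-1,4-dien-1-yl}methyl benzoate | O=C(OCC1=C[C@@H](O[Si](CC)(CC)CC)C=CC1(OC)OC)c1ccccc1 | intermediate
13 | {(3R,4R,5S)-4,5-dihydroxy-6,6-dimethoxy-3-[(triethylsilyl)oxy]cyclohex-1-en-1-yl}methyl benzoate | O=C(OCC1=C[C@@H](O[Si](CC)(CC)CC)[C@H](O)[C@H](O)C1(OC)OC)c1ccccc1 | intermediate
14 | [(3R,4S,5S)-3,4,5-trihydroxy-6-oxocyclohex-1-en-1-yl]methyl benzoate | O=C(OCC1=C[C@@H](O)[C@H](O)[C@H](O)C1=O)c1ccccc1 | intermediate
15 | [(3R,4S,5R,6S)-3,4,5,6-tetrahydroxycyclohex-1-en-1-yl]methyl benzoate | O=C(OCC1=C[C@@H](O)[C@H](O)[C@H](O)[C@H]1O)c1ccccc1 | intermediate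
16 | trimethyl orthobenzoate, (trimethoxymethyl)benzene | COC(OC)(OC)c1ccccc1 | starting material
17 | cyclic methyl orthobenzoate of 15 across O4 and O5 (2-methoxy-2-phenyl-1,3-dioxolane fused at C4/C5, configuration at C3 to C6 as in 15, either configuration at the orthoester carbon) | O=C(OCC1=C[C@@H](O)[C@@H]2OC(OC)(c3ccccc3)O[C@@H]2[C@H]1O)c1ccccc1 | intermediate
18 | [(3R,4S,5R,6S)-5-(benzoyloxy)-3,4,6-trihydroxycyclohex-1-en-1-yl]methyl benzoate | O=C(OCC1=C[C@@H](O)[C@H](O)[C@H](OC(=O)c2ccccc2)[C@H]1O)c1ccccc1 | target

## Step count and least certain steps

Total step count: 13. Longest linear sequence: 13 steps (1 to 18).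

**Step 2 (key step).**
- What may go wrong: oxidation at the benzylic CH2–O position in competition with addition to the ring, or methanolysis of the silyl ether followed by oxidation of the freed alkoxide; partial hydrolysis of the bisketal during work-up.
- Fallback: bring in C7 after the dearomatisation. Commercial 2-bromo-1,4-dimethoxybenzene F1 would be electrolysed in methanol 3 under the same regime to give 1-bromo-3,3,6,6-tetramethoxycyclohexa-1,4-diene F2. Bromine–lithium exchange (n-BuLi, THF, −78 °C) would give (3,3,6,6-tetramethoxycyclohexa-1,4-dien-1-yl)lithium F3, which is trapped with monomeric formaldehyde to give (3,3,6,6-tetramethoxycyclohexa-1,4-dien-1-yl)methanol F4. Dilute aqueous acetic acid in acetone should then hydrolyse the C3 ketal. The fallback sets out from 3 (with F1) and returns to the route at 6, bypassing 2, 4 and 5.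

**Step 7.**
- What may go wrong: insufficient facial discrimination if the iodovinyl arm does not dominate binding to the catalyst (this also depends on iodine having entered C4 in step 6); loss of material by acid-induced aromatisation during work-up.
- Fallback: resolution instead of asymmetric reduction. Luche reduction of 9 (NaBH4, CeCl3·7H2O, MeOH, −78 °C) would give 10 together with its enantiomer [(3S)-3-hydroxy-4-iodo-6,6-dimethoxycyclohexa-1,4-dien-1-yl]methyl benzoate F5. Acetylation (Ac2O, pyridine) would give [(3R)-3-acetoxy-4-iodo-6,6-dimethoxycyclohexa-1,4-dien-1-yl]methyl benzoate F6 and its enantiomer [(3S)-3-acetoxy-4-iodo-6,6-dimethoxycyclohexa-1,4-dien-1-yl]methyl benzoate F7. Hydrolysis with Burkholderia cepacia lipase (pH 7 buffer, methyl tert-butyl ether) should, by the Kazlauskas rule with the iodovinyl arm as the large group, cleave F6 faster and leave F7. The fallback sets out from 9 and returns at 10.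

**Step 10.**
- What may go wrong: competing osmylation of the trisubstituted C1=C2 bond, over-oxidation of both alkenes, or eroded facial selectivity.
- Fallback: deactivate C1=C2 by conjugation instead of by an allylic ester. From 12, K2CO3 in MeOH at 0 °C would remove the benzoate to give {(3S)-6,6-dimethoxy-3-[(triethylsilyl)oxy]cyclohexa-1,4-dien-1-yl}methanol F8. MnO2 in CH2Cl2 would give (3S)-6,6-dimethoxy-3-[(triethylsilyl)oxy]cyclohexa-1,4-diene-1-carbaldehyde F9, in which OsO4 with N-methylmorpholine N-oxide can reach only C4=C5, giving (3R,4R,5S)-4,5-dihydroxy-6,6-dimethoxy-3-[(triethylsilyl)oxy]cyclohex-1-ene-1-carbaldehyde F10. Luche reduction would give {(3R,4R,5S)-4,5-dihydroxy-6,6-dimethoxy-3-[(triethylsilyl)oxy]cyclohex-1-en-1-yl}methanol F11, and benzoyl chloride 7 with 2,4,6-collidine at −40 °C should acylate the primary hydroxyl. The fallback sets out from 12 and returns at 13.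

**Step 13.**
- What may go wrong: poor regioselectivity in the collapse of the hemiorthoester (benzoate on O4) if the ring does not hold O5 axial, competing orthoester formation at the trans-diols, or acyl migration during work-up.
- Fallback: fix the benzoate on O5 before C6 is reduced. From 13, Et3SiCl and imidazole should silylate the C4 hydroxyl in preference to the C5 hydroxyl, which is flanked by the quaternary ketal carbon, giving {(3R,4R,5S)-5-hydroxy-6,6-dimethoxy-3,4-bis[(triethylsilyl)oxy]cyclohex-1-en-1-yl}methyl benzoate F12. Benzoyl chloride 7 with pyridine and 4-(dimethylamino)pyridine would give [(3R,4R,5S)-5-(benzoyloxy)-6,6-dimethoxy-3,4-bis[(triethylsilyl)oxy]cyclohex-1-en-1-yl]methyl benzoate F13. AcOH/THF/H2O would unveil [(3R,4S,5S)-5-(benzoyloxy)-3,4-dihydroxy-6-oxocyclohex-1-en-1-yl]methyl benzoate F14, and Me4NBH(OAc)3, directed by the C4 hydroxyl, should reduce C6 in the 1,3-anti sense. The fallback sets out from 13 and returns at 18, bypassing 14 to 17.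

## Further compounds

F1 | step 2 | 2-bromo-1,4-dimethoxybenzene | COc1ccc(OC)c(Br)c1
F2 | step 2 | 1-bromo-3,3,6,6-tetramethoxycyclohexa-1,4-diene | COC1(OC)C=CC(OC)(OC)C(Br)=C1
F3 | step 2 | (3,3,6,6-tetramethoxycyclohexa-1,4-dien-1-yl)lithium | [Li]C1=CC(OC)(OC)C=CC1(OC)OC
F4 | step 2 | (3,3,6,6-tetramethoxycyclohexa-1,4-dien-1-yl)methanol | COC1(OC)C=CC(OC)(OC)C(CO)=C1
F5 | step 7 | [(3S)-3-hydroxy-4-iodo-6,6-dimethoxycyclohexa-1,4-dien-1-yl]methyl benzoate | O=C(OCC1=C[C@H](O)C(I)=CC1(OC)OC)c1ccccc1
F6 | step 7 | [(3R)-3-acetoxy-4-iodo-6,6-dimethoxycyclohexa-1,4-dien-1-yl]methyl benzoate | O=C(OCC1=C[C@@H](OC(C)=O)C(I)=CC1(OC)OC)c1ccccc1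
F7 | step 7 | [(3S)-3-acetoxy-4-iodo-6,6-dimethoxycyclohexa-1,4-dien-1-yl]methyl benzoate | O=C(OCC1=C[C@H](OC(C)=O)C(I)=CC1(OC)OC)c1ccccc1
F8 | step 10 | {(3S)-6,6-dimethoxy-3-[(triethylsilyl)oxy]cyclohexa-1,4-dien-1-yl}methanol | OCC1=C[C@@H](O[Si](CC)(CC)CC)C=CC1(OC)OC
F9 | step 10 | (3S)-6,6-dimethoxy-3-[(triethylsilyl)oxy]cyclohexa-1,4-diene-1-carbaldehyde | O=CC1=C[C@@H](O[Si](CC)(CC)CC)C=CC1(OC)OC
F10 | step 10 | (3R,4R,5S)-4,5-dihydroxy-6,6-dimethoxy-3-[(triethylsilyl)oxy]cyclohex-1-ene-1-carbaldehyde | O=CC1=C[C@@H](O[Si](CC)(CC)CC)[C@H](O)[C@H](O)C1(OC)OC
F11 | step 10 | {(3R,4R,5S)-4,5-dihydroxy-6,6-dimethoxy-3-[(triethylsilyl)oxy]cyclohex-1-en-1-yl}methanol | OCC1=C[C@@H](O[Si](CC)(CC)CC)[C@H](O)[C@H](O)C1(OC)OC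
F12 | step 13 | {(3R,4R,5S)-5-hydroxy-6,6-dimethoxy-3,4-bis[(triethylsilyl)oxy]cyclohex-1-en-1-yl}methyl benzoate | O=C(OCC1=C[C@@H](O[Si](CC)(CC)CC)[C@H](O[Si](CC)(CC)CC)[C@H](O)C1(OC)OC)c1ccccc1
F13 | step 13 | [(3R,4R,5S)-5-(benzoyloxy)-6,6-dimethoxy-3,4-bis[(triethylsilyl)oxy]cyclohex-1-en-1-yl]methyl benzoate | O=C(OCC1=C[C@@H](O[Si](CC)(CC)CC)[C@H](O[Si](CC)(CC)CC)[C@H](OC(=O)c2ccccc2)C1(OC)OC)c1ccccc1
F14 | step 13 | [(3R,4S,5S)-5-(benzoyloxy)-3,4-dihydroxy-6-oxocyclohex-1-en-1-yl]methyl benzoate | O=C(OCC1=C[C@@H](O)[C@H](O)[C@H](OC(=O)c2ccccc2)C1=O)c1ccccc1
A1 | alternative 1 | 3-[(3S,6R)-3,6-diacetoxycyclohexa-1,4-diene-1-carbonyl]-1,3-oxazolidin-2-one | O=C(N1CCOC1=O)C1=C[C@@H](OC(C)=O)C=C[C@H]1OC(C)=O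
A2 | alternative 1 | (1E,3E)-buta-1,3-diene-1,4-diyl diacetate | CC(=O)O/C=C/C=C/OC(C)=O
A3 | alternative 1 | 3-propioloyl-1,3-oxazolidin-2-one | C#CC(=O)N1CCOC1=O
A4 | alternative 2 | (1S,2S)-3-bromocyclohexa-3,5-diene-1,2-diol | BrC1=CC=C[C@H](O)[C@@H]1O
A5 | alternative 2 | bromobenzene | Brc1ccccc1
A6 | alternative 3 | 3-[(3aR,7aS)-2,2-dimethyl-3a,7a-dihydro-1,3-benzodioxole-5-carbonyl]-1,3-oxazolidin-2-one | C1=C(C(=O)N2CCOC2=O)C=C[C@@H]3OC(C)(C)O[C@H]13
A7 | alternative 3 | 3-(2-oxo-2H-pyran-5-carbonyl)-1,3-oxazolidin-2-one | O=C(N1CCOC1=O)c1ccc(=O)oc1
A8 | alternative 3 | 2,2-dimethyl-1,3-dioxole | CC1(C)OC=CO1
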